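**Plan** (eudesmane locants: C1 = CH2OAc, C4 = CH(CH3), C5=C10 = ring alkene, C6 = CHOAc, C7/C8 = ring fusion, C11–C13 = acrylate carbons, C14 = ring methyl)
1. The retrosynthesis cuts the ring-fusion bond C7–C8, the lactone acyl–O bond and the tetrasubstituted alkene C5=C10 together, leaving an allylboronate (C1–C7, C11–C13) and 3-methylbut-3-enal (C8–C10, C14).
2. Enabling feature: the α-methylene-γ-lactone (ring B: O–C8–C7–C11–C12) is what an acrylate-type allyl unit C13–C11–C7 gives on adding to an aldehyde carbon C8. The only alkene of the cyclohexene (ring A), C5=C10, lies across the ring from C7–C8, so the cis lactone holds two 1,1-disubstituted alkenes (C5=CH2, C10=CH2) within reach for metathesis.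
3. Forward: (S)-citronellal gives the C1–C6 enal; alkynylation with methyl propiolate adds C7, C11 and C12; hydroalumination–iodination and a borylmethyl Negishi coupling add C13. The last step joins the allylboronate and the aldehyde in one flask, closing ring B first (allylboration–lactonization) and then ring A (metathesis).
4. Stereochemistry: C4 comes from citronellal, C6 from the catalyst-controlled alkynylation, C7 from C6 (allylic strain in the allylboration), and C8 from the alkene geometry of the allylboronate through the chair transition state.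

Key step: step 11

Remark: (S)-(−)-citronellal, methyl propiolate, 3-methylbut-3-en-1-ol, (R,R)-ProPhenol and 2-(iodomethyl)-4,4,5,5-tetramethyl-1,3,2-dioxaborolane are taken as purchased; the (R,R) ligand is assumed to deliver the 4S alcohol in step 6, and its enantiomer would be used if the sense is the opposite.

**Step 1**
Reactants: 1 (S)-citronellal
Product: 2 (6S)-8,8-dimethoxy-2,6-dimethyloct-2-ene
Conditions: HC(OMe)3, MeOH, PPTS (cat.), rt
Reagents that add atoms: trimethyl orthoformate, COC(OC)OC
Why: Acid-catalysed acetalization with the orthoformate as water scavenger masks the aldehyde before ozonolysis and leaves the methyl-bearing stereocentre untouched.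

**Step 2**
Reactants: 2 (6S)-8,8-dimethoxy-2,6-dimethyloct-2-ene
Product: 4 (4S)-6,6-dimethoxy-4-methylhexan-1-ol, via aldehyde 3 (not isolated)
Conditions: O3, CH2Cl2/MeOH, −78 °C; then NaBH4, −78 to 0 °C
Reagents that add atoms: ozone, [O-][O+]=O
Why: Ozonolysis cleaves the only alkene and borohydride reduces aldehyde 3 in the same flask to the primary alcohol, the acetal being inert to both.

**Step 3**
Reactants: 4 (4S)-6,6-dimethoxy-4-methylhexan-1-ol
Product: 5 (4S)-6,6-dimethoxy-4-methylhexyl acetate
Conditions: Ac2O, pyridine, DMAP (cat.), CH2Cl2, 0 °C to rt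
Reagents that add atoms: acetic anhydride, CC(=O)OC(C)=O
Why: DMAP-catalysed O-acetylation installs the C1 acetate of the target at the outset.

**Step 4**
Reactants: 5 (4S)-6,6-dimethoxy-4-methylhexyl acetate
Product: 6 (4S)-4-methyl-6-oxohexyl acetate
Conditions: PPTS, acetone/H2O (9:1), 50 °C
Reagents that add atoms: water, O
Why: Mild acid-catalysed acetal hydrolysis frees the aldehyde without touching the acetate.

**Step 5**
Reactants: 6 (4S)-4-methyl-6-oxohexyl acetate
Product: 7 (4S)-5-formyl-4-methylhex-5-en-1-yl acetate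
Conditions: 37% aq. HCHO, pyrrolidine (10 mol%), propionic acid (10 mol%), i-PrOH, 45 °C
Reagents that add atoms: formaldehyde, C=O
Why: Organocatalytic α-methylenation (enamine Mannich condensation, then amine elimination) should give the 2-substituted acrolein, and the short reaction time protects the adjacent stereocentre.

**Step 6**
Reactants: 7 (4S)-5-formyl-4-methylhex-5-en-1-yl acetate; 8 methyl propiolate
Product: 9 methyl (4S,6S)-9-acetoxy-4-hydroxy-6-methyl-5-methylidenenon-2-ynoate
Conditions: (R,R)-ProPhenol (20 mol%), ZnMe2 (3 equiv), Ph3PO (40 mol%), toluene, 4 °C; aq. NH4Cl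
Reagents that add atoms: none
Why: Zinc–ProPhenol-catalysed enantioselective alkynylation of an α-branched enal should set the 4S carbinol (future C6) by catalyst control, the (R,R) ligand being the one assumed to deliver this face.

**Step 7**
Reactants: 9 methyl (4S,6S)-9-acetoxy-4-hydroxy-6-methyl-5-methylidenenon-2-ynoate
Product: 11 methyl (2Z,4R,6S)-9-acetoxy-4-hydroxy-2-iodo-6-methyl-5-methylidenenon-2-enoate, via alkenylalanate 10 (not isolated)
Conditions: NaAlH2(OCH2CH2OMe)2 (Red-Al), THF, −72 °C; then NIS, −72 to −20 °C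
Reagents that add atoms: N-iodosuccinimide, O=C1CCC(=O)N1I
Why: Alkoxide-directed trans-hydroalumination of the γ-hydroxy ynoate places aluminium on C2 cis to the carbinol carbon (five-membered alanate 10), and iodinolysis with retention should give the Z iodide while the low temperature spares both esters.

**Step 8**
Reactants: 11 methyl (2Z,4R,6S)-9-acetoxy-4-hydroxy-2-iodo-6-methyl-5-methylidenenon-2-enoate
Product: 12 methyl (2E,4R,6S)-9-acetoxy-4-hydroxy-6-methyl-5-methylidene-2-[(4,4,5,5-tetramethyl-1,3,2-dioxaborolan-2-yl)methyl]non-2-enoate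
Conditions: ICH2Bpin, Zn dust, THF, rt (gives pinBCH2ZnI in the flask); then 11, Pd(PPh3)4 (5 mol%), THF, rt to 40 °C
Reagents that add atoms: [(4,4,5,5-tetramethyl-1,3,2-dioxaborolan-2-yl)methyl]zinc iodide, I[Zn]CB1OC(C)(C)C(C)(C)O1
Why: Zinc insertion into the iodomethylboronate gives the borylmethylzinc iodide, and its Negishi coupling at zerovalent palladium (oxidative addition to the alkenyl iodide, transmetalation, reductive elimination) proceeds with retention of alkene geometry and should give the 2-(alkoxycarbonyl)allylboronate with CH2B cis to the carbinol carbon.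

**Step 9**
Reactants: 12 methyl (2E,4R,6S)-9-acetoxy-4-hydroxy-6-methyl-5-methylidene-2-[(4,4,5,5-tetramethyl-1,3,2-dioxaborolan-2-yl)methyl]non-2-enoate
Product: 13 methyl (2E,4R,6S)-4,9-diacetoxy-6-methyl-5-methylidene-2-[(4,4,5,5-tetramethyl-1,3,2-dioxaborolan-2-yl)methyl]non-2-enoate
Conditions: Ac2O, pyridine, DMAP (cat.), CH2Cl2, 0 °C
Reagents that add atoms: acetic anhydride, CC(=O)OC(C)=O
Why: Acetylation of the secondary alcohol installs the C6 acetate of the target, and the pinacol boronate tolerates these conditions.

**Step 10**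
Reactants: 14 3-methylbut-3-en-1-ol
Product: 15 3-methylbut-3-enal
Conditions: Dess–Martin periodinane, pyridine, CH2Cl2, 0 °C; filtered solution used at once
Reagents that add atoms: none
Why: Buffered Dess–Martin oxidation should give the β,γ-unsaturated aldehyde without isomerization into conjugation.

**Step 11**
Reactants: 13 methyl (2E,4R,6S)-4,9-diacetoxy-6-methyl-5-methylidene-2-[(4,4,5,5-tetramethyl-1,3,2-dioxaborolan-2-yl)methyl]non-2-enoate; 15 3-methylbut-3-enal
Product: 18 1,6-O,O-diacetylbritannilactone, via pinacol borate 16 (not isolated), via lactone diene 17 (not isolated)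
Conditions: 15 (3 equiv), toluene, 80 °C; excess 15 removed under reduced pressure, toluene added; then [1,3-bis(2-methylphenyl)imidazolidin-2-ylidene]dichloro(2-isopropoxybenzylidene)ruthenium (10 mol%), 1,4-benzoquinone (20 mol%), 90 °C, argon sparge; one flask
Reagents that add atoms: none
Why: Thermal allylboration through a closed six-membered chair transition state joins C7 to the aldehyde carbon C8 with allyl transposition that creates the exocyclic methylene; borate 16 then acylates on the methyl ester (5-exo-trig) to give cis lactone 17, and the ruthenium alkylidene joins C5=CH2 and C10=CH2 through a ruthenacyclobutane with loss of ethene, closing the six-membered ring A by ring-closing metathesis as C5=C10. The closest known reactions are the lactone-forming allylboration of aldehydes with 2-(alkoxycarbonyl)allylboronates and ring-closing metathesis to tetrasubstituted cyclohexenes. C8 is set relative to C7 by the chair, in which the alkene geometry of 13 (C6 cis to CH2B) places C6 axial and the aldehyde residue equatorial, giving the syn adduct and hence the cis ring fusion. C7 is set by C6 through allylic 1,3-strain: the C6–H bond eclipses the alkene and the aldehyde should add anti to the bulky C5 alkenyl branch, on the face that carries the smaller acetoxy group, which gives the all-cis C6/C7/C8 array of the target. The selectivity needed is ring closure between C5 and C10 and not onto the exocyclic methylene; the cis placement of the two electron-rich alkenes on the lactone and the low metathesis reactivity of the electron-poor acrylate alkene should secure it, while benzoquinone suppresses hydride-mediated alkene migration.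

**Compound list**
1 | (S)-citronellal, (3S)-3,7-dimethyloct-6-enal | C[C@@H](CCC=C(C)C)CC=O | starting material
2 | (6S)-8,8-dimethoxy-2,6-dimethyloct-2-ene | C[C@@H](CCC=C(C)C)CC(OC)OC | intermediate
3 | (4S)-6,6-dimethoxy-4-methylhexanal | C[C@@H](CCC=O)CC(OC)OC | intermediate
4 | (4S)-6,6-dimethoxy-4-methylhexan-1-ol | C[C@@H](CCCO)CC(OC)OC | intermediate
5 | (4S)-6,6-dimethoxy-4-methylhexyl acetate | C[C@@H](CCCOC(C)=O)CC(OC)OC | intermediate
6 | (4S)-4-methyl-6-oxohexyl acetate | C[C@@H](CCCOC(C)=O)CC=O | intermediate
7 | (4S)-5-formyl-4-methylhex-5-en-1-yl acetate | C[C@@H](CCCOC(C)=O)C(=C)C=O | intermediate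
8 | methyl propiolate | C#CC(=O)OC | starting material
9 | methyl (4S,6S)-9-acetoxy-4-hydroxy-6-methyl-5-methylidenenon-2-ynoate | COC(=O)C#C[C@@H](O)C(=C)[C@@H](C)CCCOC(C)=O | intermediate
10 | sodium cyclic alkenylalanate of 9 (aluminium on C2, bridged to the C4 oxygen, two 2-methoxyethoxy ligands) | [Na+].COCCO[Al-]1(OCCOC)O[C@H](C=C1C(=O)OC)C(=C)[C@@H](C)CCCOC(C)=O | intermediate
11 | methyl (2Z,4R,6S)-9-acetoxy-4-hydroxy-2-iodo-6-methyl-5-methylidenenon-2-enoate | COC(=O)/C(I)=C/[C@@H](O)C(=C)[C@@H](C)CCCOC(C)=O | intermediate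
12 | methyl (2E,4R,6S)-9-acetoxy-4-hydroxy-6-methyl-5-methylidene-2-[(4,4,5,5-tetramethyl-1,3,2-dioxaborolan-2-yl)methyl]non-2-enoate | COC(=O)/C(CB1OC(C)(C)C(C)(C)O1)=C/[C@@H](O)C(=C)[C@@H](C)CCCOC(C)=O | intermediate
13 | methyl (2E,4R,6S)-4,9-diacetoxy-6-methyl-5-methylidene-2-[(4,4,5,5-tetramethyl-1,3,2-dioxaborolan-2-yl)methyl]non-2-enoate | COC(=O)/C(CB1OC(C)(C)C(C)(C)O1)=C/[C@@H](OC(C)=O)C(=C)[C@@H](C)CCCOC(C)=O | intermediate
14 | 3-methylbut-3-en-1-ol | CC(=C)CCO | starting material
15 | 3-methylbut-3-enal | CC(=C)CC=O | intermediate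
16 | methyl (3R,4R)-3-[(1R,3S)-1,6-diacetoxy-3-methyl-2-methylidenehexyl]-6-methyl-2-methylidene-4-[(4,4,5,5-tetramethyl-1,3,2-dioxaborolan-2-yl)oxy]hept-6-enoate | COC(=O)C(=C)[C@@H]([C@@H](OC(C)=O)C(=C)[C@@H](C)CCCOC(C)=O)[C@@H](CC(C)=C)OB1OC(C)(C)C(C)(C)O1 | intermediate
17 | (1R,3S)-6-acetoxy-3-methyl-2-methylidene-1-[(2R,3R)-4-methylidene-2-(2-methylprop-2-en-1-yl)-5-oxooxolan-3-yl]hexyl acetate | C=C1C(=O)O[C@H](CC(C)=C)[C@@H]1[C@@H](OC(C)=O)C(=C)[C@@H](C)CCCOC(C)=O | intermediate
18 | 1,6-O,O-diacetylbritannilactone (4S,6R,7R,8R in the locants used here; cis-fused lactone, C6 acetate cis to it) | C=C1C(=O)O[C@@H]2CC(C)=C([C@@H](C)CCCOC(C)=O)[C@H](OC(C)=O)[C@H]12 | target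

**Total step count:** 11
**Longest linear sequence:** 10 (steps 1–9 and 11)

**Steps most likely to fail**

Step 11. The ring closure may stall, because the ruthenium must load onto a 1,1-disubstituted alkene and then form a tetrasubstituted alkene next to two branched carbons; aldehyde 15 may also drift into conjugation on prolonged heating, and facial control at C7 may erode. Fallback by relay ring closure, setting out from 13 and coming back at 18: Wittig reaction of the ylide from (hex-5-en-1-yl)triphenylphosphonium bromide (NaN(SiMe3)2, THF) with 4,4-dimethoxybutan-2-one gives 9,9-dimethoxy-7-methylnona-1,6-diene F1, and mild hydrolysis (PPTS, wet acetone) gives 3-methylnona-3,8-dienal F2. Thermal allylboration of 13 with F2 gives the relay pinacol borate F3, which lactonizes to the relay lactone F4. The ruthenium catalyst then loads on the terminal vinyl group, expels cyclopentene to place the metal on C10, and closes ring A onto C5=CH2 to give 18.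

Step 8. Transmetalation of the borylmethylzinc reagent may be slow and the reagent may be protonated by the free hydroxyl, leaving reduced or unreacted iodide. Fallback that installs C13 as an oxygenated carbon first, setting out from 11 and coming back at 12: Stille coupling of 11 with (tributylstannyl)methanol (Pd(PPh3)4, dioxane, 80 °C) gives methyl (2E,4R,6S)-9-acetoxy-4-hydroxy-2-(hydroxymethyl)-6-methyl-5-methylidenenon-2-enoate F5. Selective acetylation of the primary hydroxyl (AcCl, 2,4,6-collidine, CH2Cl2, −78 °C) gives methyl (2E,4R,6S)-9-acetoxy-2-(acetoxymethyl)-4-hydroxy-6-methyl-5-methylidenenon-2-enoate F6. Palladium-catalysed borylation of the primary allylic acetate with B2pin2 (Pd2(dba)3, DMSO, 50 °C) gives 12.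

Step 6. Facial control by the catalyst may be insufficient on an α-branched acrolein that carries a neighbouring stereocentre, giving both C6 epimers. Fallback by reagent-controlled reduction, setting out from 7 and coming back at 9: the lithium acetylide of 8 (LiN(SiMe3)2, THF, −78 °C) adds to 7 without control and gives methyl (6S)-9-acetoxy-4-hydroxy-6-methyl-5-methylidenenon-2-ynoate F7 as both C4 epimers. Dess–Martin oxidation gives methyl (6S)-9-acetoxy-6-methyl-5-methylidene-4-oxonon-2-ynoate F8. Reduction with (S)-Alpine-Borane (from (−)-α-pinene; the alkynyl group acts as the small substituent) gives 9.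

**Further compounds**
F1 | step 11 | 9,9-dimethoxy-7-methylnona-1,6-diene (E/Z mixture) | C=CCCCC=C(C)CC(OC)OC
F2 | step 11 | 3-methylnona-3,8-dienal (E/Z mixture) | C=CCCCC=C(C)CC=O
F3 | step 11 | methyl (3R,4R)-3-[(1R,3S)-1,6-diacetoxy-3-methyl-2-methylidenehexyl]-6-methyl-2-methylidene-4-[(4,4,5,5-tetramethyl-1,3,2-dioxaborolan-2-yl)oxy]dodeca-6,11-dienoate | COC(=O)C(=C)[C@@H]([C@@H](OC(C)=O)C(=C)[C@@H](C)CCCOC(C)=O)[C@@H](CC(C)=CCCCC=C)OB1OC(C)(C)C(C)(C)O1
F4 | step 11 | (1R,3S)-6-acetoxy-3-methyl-2-methylidene-1-[(2R,3R)-4-methylidene-2-(2-methylocta-2,7-dien-1-yl)-5-oxooxolan-3-yl]hexyl acetate | C=C1C(=O)O[C@H](CC(C)=CCCCC=C)[C@@H]1[C@@H](OC(C)=O)C(=C)[C@@H](C)CCCOC(C)=O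
F5 | step 8 | methyl (2E,4R,6S)-9-acetoxy-4-hydroxy-2-(hydroxymethyl)-6-methyl-5-methylidenenon-2-enoate | COC(=O)/C(CO)=C/[C@@H](O)C(=C)[C@@H](C)CCCOC(C)=O
F6 | step 8 | methyl (2E,4R,6S)-9-acetoxy-2-(acetoxymethyl)-4-hydroxy-6-methyl-5-methylidenenon-2-enoate | COC(=O)/C(COC(C)=O)=C/[C@@H](O)C(=C)[C@@H](C)CCCOC(C)=O
F7 | step 6 | methyl (6S)-9-acetoxy-4-hydroxy-6-methyl-5-methylidenenon-2-ynoate (both C4 epimers) | COC(=O)C#CC(O)C(=C)[C@@H](C)CCCOC(C)=O
F8 | step 6 | methyl (6S)-9-acetoxy-6-methyl-5-methylidene-4-oxonon-2-ynoate | COC(=O)C#CC(=O)C(=C)[C@@H](C)CCCOC(C)=O
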